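**Retrosynthetic overview**

1. Target 28 comes from the 19-alcohol 24 and (E)-4-acetoxycinnamic acid; the 13(16),14-diene comes from a methyl ketone (enol triflate, Stille coupling), the 7α,8α-diol from the C7=C8 alkene (the enone alkene of carvone), and C11–C13 from a C9=C11 methylene by hydroboration and alkylation.
2. Key disconnection: the C3–C4 bond of ring A, made from the vinyl δ-lactone 10 by an Ireland–Claisen ring contraction that builds the C4 quaternary centre with C19 as a carboxyl and expels the C1 oxygen.
3. Enabling feature: C4 carries an oxidised carbon (C19) and C1 sits on the neighbouring ring-B atom C10, so C19 and C1 can be tied across the C5–C10 ring-fusion bond in a six-membered lactone (O–C19–C4–C5–C10–C1); its enolate and the vinyl group on C1 (C2=C3) form the 1,5-diene C4=C19–O–C1–C2=C3.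
4. Lactone 10 comes from an aldol reaction of acrolein with the C10 enolate of a keto ester made from (R)-carvone (this sets C10 and C1); the ester carbon C19 is the terminal carbon of the carvone isopropenyl group.
5. Ring order: ring B is the carvone ring and is never formed; the temporary lactone ring is made in step 5; ring A is the only carbocycle closed and is closed last, in step 7.

Key step: step 7

Remark: labdane numbering is used (ring A = C1–C5 and C10, ring B = C5–C10, C19 = the oxygenated carbon on C4); 3–6 and 8–11 are carried as mixtures at C4 (3 also at its carbinol carbon, 6 also at C10), which is of no consequence because these centres are planarised or reset later.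

**Step 1**
Reactants: 1 (R)-(−)-carvone
Product: 3 (5R)-5-(1-hydroxypropan-2-yl)-2-methylcyclohex-2-en-1-ol, via bis-borane adduct 2 (not isolated)
Conditions: 9-BBN (2.5 equiv), THF, 0 °C to rt; then NaOH, H2O2, H2O, 0 °C to rt
Reagents that add atoms: hydrogen peroxide OO
Why: Hydroboration-oxidation: 9-BBN reduces the enone carbonyl in the 1,2 sense and adds to the 1,1-disubstituted isopropenyl alkene (boron on the terminal carbon) much faster than to the trisubstituted ring alkene, so oxidation should give the diol; the carvone stereocentre is untouched and the two new centres form unselectively, which does not matter.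

**Step 2**
Reactants: 3 (5R)-5-(1-hydroxypropan-2-yl)-2-methylcyclohex-2-en-1-ol
Product: 4 keto acid 2-[(1R)-4-methyl-5-oxocyclohex-3-en-1-yl]propanoic acid
Conditions: CrO3, H2SO4, H2O, acetone, 0 °C
Reagents that add atoms: water O
Why: Jones oxidation should convert the primary alcohol into the carboxylic acid (the future C19) and the allylic alcohol back into the enone in one operation; no stereocentre is set.

**Step 3**
Reactants: 4 keto acid 2-[(1R)-4-methyl-5-oxocyclohex-3-en-1-yl]propanoic acid
Product: 5 methyl 2-[(1R)-4-methyl-5-oxocyclohex-3-en-1-yl]propanoate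
Conditions: MeOH, H2SO4 (cat.), reflux
Reagents that add atoms: methanol CO
Why: Fischer esterification of an unhindered acid; the methyl ester is the acyl partner for the later lactone closure.

**Step 4**
Reactants: 5 methyl 2-[(1R)-4-methyl-5-oxocyclohex-3-en-1-yl]propanoate
Product: 6 methyl 2-[(1R)-4,6-dimethyl-5-oxocyclohex-3-en-1-yl]propanoate
Conditions: LiN(iPr)2 (1.05 equiv), THF, −78 °C; MeI, −78 to 0 °C
Reagents that add atoms: iodomethane CI
Why: Enolate alkylation: kinetic deprotonation occurs at the ketone α'-CH2 (C10), far more acidic than the ester α-CH, and C-methylation introduces C20; the configuration at C10 is unimportant because C10 is enolised again in step 5.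

**Step 5**
Reactants: 6 methyl 2-[(1R)-4,6-dimethyl-5-oxocyclohex-3-en-1-yl]propanoate; 7 acrolein
Product: 9 vinyl lactone (1R,4aS,8aR)-1-ethenyl-4,7,8a-trimethyl-4,4a,5,8a-tetrahydro-1H-isochromene-3,8-dione, via aldol alkoxide 8 (not isolated)
Conditions: LiN(iPr)2 (1.1 equiv), THF, −78 to −30 °C; 7, −78 °C; then 0 °C; H2O
Reagents that add atoms: none
Why: Aldol addition then lactonisation: the tetrasubstituted lithium enolate should add to acrolein at C10 anti to the C5 side chain (the sense known for alkylation of 6-methylcarvone, which places the C10 methyl cis and C1 trans to C4) through a closed Zimmerman–Traxler chair with the vinyl group equatorial, which sets C1 with its oxygen syn to the C10 methyl, and the alkoxide then attacks the methyl ester to close the trans-fused δ-lactone in which the vinyl group is axial.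

**Step 6**
Reactants: 9 vinyl lactone (1R,4aS,8aR)-1-ethenyl-4,7,8a-trimethyl-4,4a,5,8a-tetrahydro-1H-isochromene-3,8-dione
Product: 10 methylidene lactone (1R,4aS,8aS)-1-ethenyl-4,7,8a-trimethyl-8-methylidene-1,4,4a,5,8,8a-hexahydro-3H-isochromen-3-one
Conditions: Zn, CH2Br2, TiCl4, THF/CH2Cl2, 0 °C to rt
Reagents that add atoms: dibromomethane BrCBr
Why: Takai–Lombardo methylenation converts hindered and conjugated ketones into methylene compounds without touching lactones; it introduces C11 and removes the enone, so that C4–H of the lactone is the only acidic C–H in the key step.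

**Step 7**
Reactants: 10 methylidene lactone (1R,4aS,8aS)-1-ethenyl-4,7,8a-trimethyl-8-methylidene-1,4,4a,5,8,8a-hexahydro-3H-isochromen-3-one
Product: 13 trienoic acid (12,13,14,15,16-pentanorlabda-1,7,9(11)-trien-19-oic acid), via silyl ketene acetal 11 (not isolated), via trimethylsilyl ester 12 (not isolated)
Conditions: LiN(iPr)2 (1.3 equiv), Me3SiCl/Et3N, THF, −78 °C; toluene, 110 °C; then 10% aq. citric acid, THF, rt
Reagents that add atoms: none
Why: LiN(iPr)2 removes the C4 proton of 10 (the only acidic C–H once the ketone is masked as the methylene), O-silylation gives the cyclic silyl ketene acetal 11, and its C4=C19–O–C1–C2=C3 array undergoes an Ireland–Claisen [3,3]-sigmatropic shift to silyl ester 12, which is hydrolysed to 13. The closest known reaction type is the Ireland–Claisen ring contraction of six-membered lactones that carry an alkenyl group on the carbinol carbon (lactone to cyclohexene- or dihydropyran-carboxylic acid). Ring A (C1, C2, C3, C4, C5, C10) is closed by forming the C3–C4 bond while the C1–O bond of the temporary lactone breaks, through a boat-like transition state in which the two-atom C5–C10 tether, gauche because C4 and C1 are trans-diequatorial on ring B, spans the diagonal C4/C1 positions of the six-atom array. The new quaternary centre C4 is controlled by C1: the shift is suprafacial, C1 carries its hydrogen outward and its vinyl group axial on the lactone, so C3 can only bond to the α-face of C4, which puts the carboxyl carbon C19 β (axial, syn to the C10 methyl) and the C4 methyl α; the ketene acetal geometry is fixed by the ring and C5 and C10 are already set, so the trans ring fusion is not at stake. The step needs the [3,3] shift to outrun C-silylation and the much slower Cope shift of the C11=C9–C10–C1–C2=C3 diene, which the low barrier of silyl ketene acetal rearrangements should secure at 110 °C. In the same operation the C1 oxygen is expelled, C19 arrives at the carboxylic acid level and only the C1=C2 alkene remains to be hydrogenated.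

**Step 8**
Reactants: 13 trienoic acid (12,13,14,15,16-pentanorlabda-1,7,9(11)-trien-19-oic acid)
Product: 14 methyl 12,13,14,15,16-pentanorlabda-1,7,9(11)-trien-19-oate
Conditions: K2CO3, MeI, DMF, rt
Reagents that add atoms: iodomethane CI
Why: SN2 O-alkylation of the carboxylate is the reliable way to esterify the hindered axial C19 acid; the ester protects C19 during the side-chain work.

**Step 9**
Reactants: 14 methyl 12,13,14,15,16-pentanorlabda-1,7,9(11)-trien-19-oate; 15 bromoacetone
Product: 17 methyl 13-oxo-14,15-dinorlabda-1,7-dien-19-oate, via B-alkyl-9-BBN 16 (not isolated)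
Conditions: 9-BBN (1.1 equiv), THF, 0 °C to rt; then 15, potassium 2,6-di-tert-butylphenoxide, THF, 0 °C
Reagents that add atoms: none
Why: Hydroboration then borane α-alkylation: 9-BBN should add to the exocyclic C9=C11 terminus of the diene from the α-face, anti to the axial C10 methyl (boron on C11, hydrogen on C9, giving 9α-H and a β side chain), and leave the ring alkenes; the enolate of bromoacetone then forms a boron ate complex in which the primary alkyl group migrates from boron to carbon with loss of bromide, a known α-alkylation of α-halo ketones by B-alkyl-9-BBN reagents.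

**Step 10**
Reactants: 17 methyl 13-oxo-14,15-dinorlabda-1,7-dien-19-oate
Product: 18 methyl 13-oxo-14,15-dinorlabd-7-en-19-oate
Conditions: H2 (3 atm), RhCl(PPh3)3 (5 mol %), benzene, rt
Reagents that add atoms: none
Why: Homogeneous hydrogenation with RhCl(PPh3)3 reduces the cis-disubstituted C1=C2 alkene and is known to spare trisubstituted alkenes and ketones; no stereocentre is formed.

**Step 11**
Reactants: 18 methyl 13-oxo-14,15-dinorlabd-7-en-19-oate
Product: 19 methyl 7α,8α-dihydroxy-13-oxo-14,15-dinorlabdan-19-oate
Conditions: OsO4 (5 mol %), NMO, acetone/H2O, rt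
Reagents that add atoms: OsO4 O=[Os](=O)(=O)=O; N-methylmorpholine N-oxide C[N+]1([O-])CCOCC1; water O
Why: OsO4-catalysed syn-dihydroxylation of the only remaining alkene should take place on the α-face, opposite the axial C10 methyl and the β side chain at C9, and so set C7 and C8 as the 7α,8α-cis-diol.

**Step 12**
Reactants: 19 methyl 7α,8α-dihydroxy-13-oxo-14,15-dinorlabdan-19-oate
Product: 20 methyl 7α,8α-(isopropylidenedioxy)-13-oxo-14,15-dinorlabdan-19-oate
Conditions: 2-methoxypropene, PPTS (cat.), CH2Cl2, 0 °C
Reagents that add atoms: 2-methoxypropene C=C(C)OC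
Why: Kinetic acetonide formation on the cis-diol protects both hydroxyls under conditions too mild to ketalise the methyl ketone.

**Step 13**
Reactants: 20 methyl 7α,8α-(isopropylidenedioxy)-13-oxo-14,15-dinorlabdan-19-oate
Product: 21 methyl 7α,8α-(isopropylidenedioxy)-13-(trifluoromethylsulfonyloxy)-14,15-dinorlabd-13(16)-en-19-oate
Conditions: KN(SiMe3)2, THF, −78 °C; PhNTf2, −78 to 0 °C
Reagents that add atoms: N-phenylbis(trifluoromethanesulfonimide) O=S(=O)(N(c1ccccc1)S(=O)(=O)C(F)(F)F)C(F)(F)F
Why: Kinetic deprotonation of the methyl ketone by the bulky amide base occurs at the methyl group, and O-sulfonylation of the terminal enolate gives the 13(16)-enol triflate; the C19 ester has no α-hydrogen.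

**Step 14**
Reactants: 21 methyl 7α,8α-(isopropylidenedioxy)-13-(trifluoromethylsulfonyloxy)-14,15-dinorlabd-13(16)-en-19-oate; 22 tributyl(vinyl)stannane
Product: 23 methyl 7α,8α-(isopropylidenedioxy)labda-13(16),14-dien-19-oate
Conditions: Pd(PPh3)4 (5 mol %), LiCl, THF, 65 °C
Reagents that add atoms: none
Why: Stille coupling of an enol triflate with a vinylstannane is a standard route to 2-substituted buta-1,3-dienes and tolerates ester and ketal.

**Step 15**
Reactants: 23 methyl 7α,8α-(isopropylidenedioxy)labda-13(16),14-dien-19-oate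
Product: 24 alcohol 7α,8α-(isopropylidenedioxy)labda-13(16),14-dien-19-ol
Conditions: LiAlH4, THF, 0 °C to reflux; H2O work-up
Reagents that add atoms: none
Why: LiAlH4 reduces the hindered axial methyl ester to the neopentyl C19 alcohol; diene and acetonide are inert to hydride.

**Step 16**
Reactants: 24 alcohol 7α,8α-(isopropylidenedioxy)labda-13(16),14-dien-19-ol; 25 (E)-4-acetoxycinnamic acid
Product: 27 protected ester 7α,8α-(isopropylidenedioxy)labda-13(16),14-dien-19-yl (E)-4-acetoxycinnamate, via acid chloride 26 (not isolated)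
Conditions: 25, (COCl)2, DMF (cat.), CH2Cl2, 0 °C to rt, evaporation; then 24, pyridine, DMAP (cat.), CH2Cl2, rt
Reagents that add atoms: none
Why: Nucleophilic acyl substitution: the acid chloride made in the flask acylates the hindered primary alcohol under pyridine/DMAP catalysis, the (E)-alkene is retained and the phenol stays masked as its acetate.

**Step 17**
Reactants: 27 protected ester 7α,8α-(isopropylidenedioxy)labda-13(16),14-dien-19-yl (E)-4-acetoxycinnamate
Product: 28 target 7α,8α-dihydroxylabda-13(16),14-dien-19-yl (E)-4-hydroxycinnamate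
Conditions: HCl (0.2 mol/L) in MeOH, 0 °C to rt
Reagents that add atoms: none
Why: Acid-catalysed transketalisation with methanol removes the isopropylidene group and acid-catalysed methanolysis cleaves the aryl acetate far faster than the hindered neopentyl cinnamate; dilute acid at room temperature should leave the 2-substituted diene and the tertiary alcohol untouched, and no stereocentre is affected.

**Compound list**

1 | (R)-(−)-carvone, (5R)-2-methyl-5-(prop-1-en-2-yl)cyclohex-2-en-1-one | O=C1C(C)=CC[C@@H](C(C)=C)C1 | starting material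
2 | bis-borane adduct of 1 (9-BBN borinate of the ring carbinol and B-alkyl-9-BBN at the side-chain CH2; epimers) | O(B2C3CCCC2CCC3)C1C(C)=CC[C@@H](C(C)CB2C3CCCC2CCC3)C1 | intermediate
3 | (5R)-5-(1-hydroxypropan-2-yl)-2-methylcyclohex-2-en-1-ol (epimers at C1 and at the side-chain CH) | OC1C(C)=CC[C@@H](C(C)CO)C1 | intermediate
4 | 2-[(1R)-4-methyl-5-oxocyclohex-3-en-1-yl]propanoic acid (epimers at C2 of the acid) | O=C1C(C)=CC[C@@H](C(C)C(=O)O)C1 | intermediate
5 | methyl 2-[(1R)-4-methyl-5-oxocyclohex-3-en-1-yl]propanoate (epimers at C2 of the ester) | O=C1C(C)=CC[C@@H](C(C)C(=O)OC)C1 | intermediate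
6 | methyl 2-[(1R)-4,6-dimethyl-5-oxocyclohex-3-en-1-yl]propanoate (epimers at ring C6 and at C2 of the ester) | O=C1C(C)=CC[C@@H](C(C)C(=O)OC)C1C | intermediate
7 | acrolein (prop-2-enal) | C=CC=O | starting material
8 | aldol alkoxide, methyl 2-[(1S,6R)-6-[(1R)-1-(lithiooxy)prop-2-enyl]-4,6-dimethyl-5-oxocyclohex-3-en-1-yl]propanoate (epimers at C2 of the ester) | O=C1C(C)=CC[C@@H](C(C)C(=O)OC)[C@]1(C)[C@H](O[Li])C=C | intermediate
9 | (1R,4aS,8aR)-1-ethenyl-4,7,8a-trimethyl-4,4a,5,8a-tetrahydro-1H-isochromene-3,8-dione (trans-fused δ-lactone, vinyl axial and anti to the 8a-methyl; epimers at C4) | O=C1C(C)=CC[C@H]2C(C)C(=O)O[C@H](C=C)[C@]12C | intermediate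
10 | (1R,4aS,8aS)-1-ethenyl-4,7,8a-trimethyl-8-methylidene-1,4,4a,5,8,8a-hexahydro-3H-isochromen-3-one (epimers at C4) | C=C1C(C)=CC[C@H]2C(C)C(=O)O[C@H](C=C)[C@]12C | intermediate
11 | trimethylsilyl ketene acetal of 10 (C3–OSiMe3, C3=C4) | C=C1C(C)=CC[C@H]2C(C)=C(O[Si](C)(C)C)O[C@H](C=C)[C@]12C | intermediate
12 | trimethylsilyl 12,13,14,15,16-pentanorlabda-1,7,9(11)-trien-19-oate | C=C1C(C)=CC[C@H]2[C@@](C)(C(=O)O[Si](C)(C)C)CC=C[C@@]21C | intermediate
13 | 12,13,14,15,16-pentanorlabda-1,7,9(11)-trien-19-oic acid (5α-H, 10β-methyl, 4α-methyl, 4β-carboxyl) | C=C1C(C)=CC[C@H]2[C@@](C)(C(=O)O)CC=C[C@@]21C | intermediate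
14 | methyl 12,13,14,15,16-pentanorlabda-1,7,9(11)-trien-19-oate | C=C1C(C)=CC[C@H]2[C@@](C)(C(=O)OC)CC=C[C@@]21C | intermediate
15 | bromoacetone (1-bromopropan-2-one) | CC(=O)CBr | starting material
16 | methyl 11-(9-borabicyclo[3.3.1]nonan-9-yl)-12,13,14,15,16-pentanorlabda-1,7-dien-19-oate (9α-H) | C12CCCC(CCC1)B2C[C@H]1C(C)=CC[C@H]2[C@@](C)(C(=O)OC)CC=C[C@@]21C | intermediate
17 | methyl 13-oxo-14,15-dinorlabda-1,7-dien-19-oate | CC(=O)CC[C@H]1C(C)=CC[C@H]2[C@@](C)(C(=O)OC)CC=C[C@@]21C | intermediate
18 | methyl 13-oxo-14,15-dinorlabd-7-en-19-oate | CC(=O)CC[C@H]1C(C)=CC[C@H]2[C@@](C)(C(=O)OC)CCC[C@@]21C | intermediate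
19 | methyl 7α,8α-dihydroxy-13-oxo-14,15-dinorlabdan-19-oate | CC(=O)CC[C@H]1[C@](C)(O)[C@H](O)C[C@H]2[C@@](C)(C(=O)OC)CCC[C@@]21C | intermediate
20 | methyl 7α,8α-(isopropylidenedioxy)-13-oxo-14,15-dinorlabdan-19-oate | CC(=O)CC[C@H]1[C@]3(C)OC(C)(C)O[C@@H]3C[C@H]2[C@@](C)(C(=O)OC)CCC[C@@]21C | intermediate
21 | methyl 7α,8α-(isopropylidenedioxy)-13-(trifluoromethylsulfonyloxy)-14,15-dinorlabd-13(16)-en-19-oate | C=C(OS(=O)(=O)C(F)(F)F)CC[C@H]1[C@]3(C)OC(C)(C)O[C@@H]3C[C@H]2[C@@](C)(C(=O)OC)CCC[C@@]21C | intermediate
22 | tributyl(vinyl)stannane | C=C[Sn](CCCC)(CCCC)CCCC | starting material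
23 | methyl 7α,8α-(isopropylidenedioxy)labda-13(16),14-dien-19-oate | C=CC(=C)CC[C@H]1[C@]3(C)OC(C)(C)O[C@@H]3C[C@H]2[C@@](C)(C(=O)OC)CCC[C@@]21C | intermediate
24 | 7α,8α-(isopropylidenedioxy)labda-13(16),14-dien-19-ol | C=CC(=C)CC[C@H]1[C@]3(C)OC(C)(C)O[C@@H]3C[C@H]2[C@@](C)(CO)CCC[C@@]21C | intermediate
25 | (E)-4-acetoxycinnamic acid | CC(=O)Oc1ccc(/C=C/C(=O)O)cc1 | starting material
26 | (E)-4-acetoxycinnamoyl chloride | CC(=O)Oc1ccc(/C=C/C(=O)Cl)cc1 | intermediate
27 | 7α,8α-(isopropylidenedioxy)labda-13(16),14-dien-19-yl (E)-4-acetoxycinnamate | C=CC(=C)CC[C@H]1[C@]3(C)OC(C)(C)O[C@@H]3C[C@H]2[C@@](C)(COC(=O)/C=C/c4ccc(OC(C)=O)cc4)CCC[C@@]21C | intermediate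
28 | 7α,8α-dihydroxylabda-13(16),14-dien-19-yl (E)-4-hydroxycinnamate | C=CC(=C)CC[C@H]1[C@](C)(O)[C@H](O)C[C@H]2[C@@](C)(COC(=O)/C=C/c3ccc(O)cc3)CCC[C@@]21C | target

**Step count and risks**

Total step count: 17. Longest linear sequence: 17 steps (1 to 28).

Steps most likely to fail:

Step 7. The silyl ketene acetal may not reach the twisted boat transition state that the trans-fused lactone demands, so that on heating it reverts, C-silylates or fragments instead of rearranging.

Step 5. Retro-aldol equilibration of the hindered aldolate before lactonisation, or weak differentiation of the two faces of acrolein, may erode the configuration at C1 on which C4 depends. The fallback sets C1 by catalyst-controlled reduction; it sets out from 6 and comes back at 9. The aldol reaction would be quenched at −78 °C to give methyl 2-[6-(1-hydroxyprop-2-enyl)-4,6-dimethyl-5-oxocyclohex-3-en-1-yl]propanoate F1 as a mixture at C1. Dess–Martin oxidation would give the vinyl ketone methyl 2-[4,6-dimethyl-5-oxo-6-(prop-2-enoyl)cyclohex-3-en-1-yl]propanoate F2. Corey–Bakshi–Shibata reduction with catecholborane, using the oxazaborolidine enantiomer that delivers hydride to the required face (the (S)-catalyst if the quaternary C10 acts as the large group), should give methyl 2-[6-[(1R)-1-hydroxyprop-2-enyl]-4,6-dimethyl-5-oxocyclohex-3-en-1-yl]propanoate F3. Catalytic camphorsulfonic acid in toluene at 50 °C would close the lactone to 9.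

Step 9. The hindered primary alkyl group may migrate too slowly in the boron ate complex, so that a ring bond of the bicyclononane migrates instead or the enolate is simply protonated. The fallback builds the side chain by Wittig homologation; it sets out from 14 and comes back at 18. Hydroboration of 14 with 9-BBN and oxidative work-up would give methyl 11-hydroxy-12,13,14,15,16-pentanorlabda-1,7-dien-19-oate F4. Dess–Martin oxidation would give methyl 11-oxo-12,13,14,15,16-pentanorlabda-1,7-dien-19-oate F5. Wittig reaction with (acetylmethylene)triphenylphosphorane would give methyl (11E)-13-oxo-14,15-dinorlabda-1,7,11-trien-19-oate F6. Hydrogenation over RhCl(PPh3)3 should reduce the enone alkene together with the C1=C2 alkene and give 18.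

**Further compounds**

F1 | step 5 | methyl 2-[6-(1-hydroxyprop-2-enyl)-4,6-dimethyl-5-oxocyclohex-3-en-1-yl]propanoate (mixture at the carbinol carbon) | O=C1C(C)=CC[C@@H](C(C)C(=O)OC)[C@]1(C)C(O)C=C
F2 | step 5 | methyl 2-[4,6-dimethyl-5-oxo-6-(prop-2-enoyl)cyclohex-3-en-1-yl]propanoate | O=C1C(C)=CC[C@@H](C(C)C(=O)OC)[C@]1(C)C(=O)C=C
F3 | step 5 | methyl 2-[6-[(1R)-1-hydroxyprop-2-enyl]-4,6-dimethyl-5-oxocyclohex-3-en-1-yl]propanoate | O=C1C(C)=CC[C@@H](C(C)C(=O)OC)[C@]1(C)[C@H](O)C=C
F4 | step 9 | methyl 11-hydroxy-12,13,14,15,16-pentanorlabda-1,7-dien-19-oate | OC[C@H]1C(C)=CC[C@H]2[C@@](C)(C(=O)OC)CC=C[C@@]21C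
F5 | step 9 | methyl 11-oxo-12,13,14,15,16-pentanorlabda-1,7-dien-19-oate | O=C[C@H]1C(C)=CC[C@H]2[C@@](C)(C(=O)OC)CC=C[C@@]21C
F6 | step 9 | methyl (11E)-13-oxo-14,15-dinorlabda-1,7,11-trien-19-oate | CC(=O)/C=C/[C@H]1C(C)=CC[C@H]2[C@@](C)(C(=O)OC)CC=C[C@@]21C
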